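## Structural features

The target is a 7,8-dihydro-6H-isochromen-6-one (azaphilone type). A 2H-pyran ring (O2, C1, C3, C4, C4a, C8a) is fused through C4a–C8a to a six-membered carbocycle (C5–C8). The two rings share a vinylogous ester that runs from O2 through C3=C4 and C4a=C5 to the C6 carbonyl, and a second enol ether C8a=C1. C3 carries a (1E,3E,5S)-3,5-dimethylhepta-1,3-dienyl chain, C5 a chlorine, C7 (S) a methyl group and a tertiary hydroxyl, and C8 (S) a hydrogen and, through C3', a (6'S)-6-methyloxane-2,4-dione. C7 and C8 are adjacent, C7 is fully substituted, C8 is flanked on its other side by the configurationally labile C3', and on the carbocycle the C8 substituent is cis to the C7 hydroxyl. Fragile points are the beta-keto lactone (acidic, enolised, reactive toward halogenating agents), the electrophilic C1 (amines, hydroxide), the tertiary alpha-ketol and the remote allylic stereocentre of the side chain. The real difficulty is the C7/C8 pair, which must be made in one absolute and relative configuration and then carried through ring construction. The key step exploits the fact that O2–C3=C4–C4a=C5–C6=O is an acylated 4-methylenepyran: C5 can be the nucleophilic exocyclic carbon of a 4-methylene-4H-pyran and C6 the carboxyl carbon of the C7 alpha-hydroxy acid, so the carbocycle closes at C5–C6 after both stereocentres are in place.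

## Logic of the disconnections

**C5–Cl (27 to 25).** The C5–Cl bond is cut first. C5 is the terminus of the dienol ether starting at O2 and the alpha-carbon of the C6 ketone, so an electrophilic chlorine should enter 25 there. Leaving the halogen to the end keeps it out of all enolate and organometallic steps. The demand is that C3' is at least as reactive, so the forward sequence accepts chlorination at both carbons (26) and then removes the C3' chlorine reductively, the vinylic C5–Cl bond being inert.

**C5–C6 (25 to 23, key cut).** Cutting C5–C6 opens the carbocycle to 23, in which C5 is an exocyclic methylene carbon and C6 a carboxyl carbon. This ring bond is remote from both stereocentres and polarised in the natural sense (enol ether carbon to acyl carbon). The gain is one ring less and an open chain on which C7 and C8 can be set. The forward step needs an acyl donor that also occupies the neighbouring tertiary hydroxyl (24) and a nucleophile released by mild base from a storable cation (22).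

**C4a–C5 (22 to 20).** Removing the methyl carbon C5 from 22 reveals the ring carbonyl of 20 (through 21). The cationic ring is exchanged for a neutral, robust heterocycle that tolerates enolate chemistry. The demand is a 1,2-addition of a methyl nucleophile to C4a while the carboxyl, the hydroxyl and the dione are shielded as their anions.

**C7–C8 (20 to 19, then 18 and 15).** This is the stereochemical cut. C7 becomes the nucleophilic carbon of 18, formed from 17, in which the configuration of 16 is stored at the acetal carbon. C8 becomes the electrophilic carbon of 15. Both stereocentres arise in one bond formation from two achiral-at-reacting-carbon partners of similar size. The demands are attack anti to the tert-butyl group (C7), one relative topicity (C8), and addition at C8 instead of C1.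

**C8=C3' (15 to 11 and 14).** The double bond is cut by a retro-condensation to the aldehyde carbon of 11 and the acidic methylene of 14. This separates the lactone, with its own stereocentre, from the heterocycle. The forward step must stop at the 1:1 adduct.

**C3–C4 and O2–C1 (11 to 9 and 8).** The ring of 11 is opened at the bond between the side-chain acyl carbon and C4 and at O2–C1, giving 9 (from 5) and 8 through 10. The two one-carbon arms on the central carbon of 8 are equivalent, so either can become C1 and the other the C8 aldehyde. 8 comes from 6 through 7 by C-formylation. The demand is clean enolate acylation at the methyl group in the presence of a masked aldehyde.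

**Side-chain alkenes (5 to 1).** The C=C bonds of 5 are cut in turn (4, 3, 2) back to 1, which supplies the stereocentre. Each olefination must be E-selective and must not epimerise the adjacent or allylic centre.

**Lactone and acetal (14 to 12; 17 to 16).** 14 is cut at the ring C–O bond and at C3'–C4' to 13 and then 12, which brings C6'. 17 is cut at its acetal to 16. Both are two-carbon or acetal extensions of chiral-pool hydroxy acids that leave the existing centres untouched.

## Other disconnections considered

**Alternative 1:** The cut is at C4a–C8a and O2–C3, giving the open-chain diynone aldehyde A2. In the forward step a secondary amine would form the enamine of the C1 aldehyde, C8a would add to C4a of the ynone (6-endo-dig), and the C1 oxygen would add to C3 of the remaining alkyne (6-endo-dig), giving the protected 5-deschloro compound A1.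
- In favour: two rings and two bonds from a linear precursor in one operation, which is better than the chosen plan (one ring, one bond). No pyrylium salt and no organometallic addition to a polyfunctional substrate are needed.
- Against: A2 combines an enolisable aldehyde, a conjugated diynone that can capture the amine catalyst, and a hindered silyloxy ketone. The amine can also add to C1 of A1, and the second closure has to beat 5-exo attack at C4.
- Structure: the C7/C8 pair must still be built on an open chain, so the alternative is equal to the chosen plan on the hardest problem.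
- Mechanism: both key steps contain an untested element, so they are equal in risk.
- Step economy: two protecting groups must be removed from A1 and C5 must still be chlorinated. Hydrolysis of a vinylogous ester methyl ether on the finished chromophore is a hazard that the chosen plan avoids. The sequence after the key step is longer (three or four steps against two).

**Alternative 2:** The cut is at C8–C3' and C8–C8a. The open-chain chloro-enone dialdehyde A4 would condense at its C8 aldehyde with C3' of 14, and the enol spanning C1 and C8a would then add to C8 (6-exo-trig), giving the carbocycle A3.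
- In favour: the lactone enters late and unprotected, and chlorine is on C5 from the start. The late chlorination problem at C3' disappears, which is better than the chosen plan on that point. C8 is created in a cyclic transition state next to C7.
- Against: A4 is an alpha-hydroxy-alpha-formyl ketone (prone to deformylation) with a beta,gamma-unsaturated aldehyde that can move into conjugation. The C1 aldehyde is less hindered than the neopentyl C8 aldehyde and should condense first. The only stereocontrol for C8 is the adjacent C7.
- Structure: A3 still lacks the pyran ring and the side chain, which would have to be added by strong-base chemistry on a substrate carrying a free dione and a free tertiary alcohol.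
- Mechanism: the reaction types are well known, so the alternative is better than the chosen key step on that point, but the chemoselectivity is less secure.
- Step economy: probably no shorter, because the pyran annulation remains.

**Alternative 3:** The cut is at C3–C4 and O2–C1. The gamma-enolate of the C4 methyl group of the aminomethylene cyclohexenone A6 would be acylated by 9, and the new C3 enol oxygen would displace dimethylamine at C1 (6-endo-trig addition–elimination), giving the protected target A5.
- In favour: this is the reaction type used in step 5 of the chosen route, so it is equal in mechanism and well supported. The side chain arrives in the last C–C bond formation, which is better for convergence and for analogues. The chlorine is already in place, which is also better.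
- Against: a strong amide base meets a fully functionalised substrate with other acidic sites (C5' of the lactone enol ether, C8). A vinylogous enolate must react at its gamma-carbon and not at oxygen. The two protecting groups come off on the finished chromophore.
- Structure: the difficult part, a cyclohexenone carrying C7, C8, the chlorine and the enaminone, is moved into the synthesis of A6 and not solved by this cut.
- Step economy: not clearly better, because the synthesis of A6 is likely to be long.

Key step: step 13

Remarks on the chemistry:
- C3' lies between two carbonyl groups and equilibrates through the enol. Every compound with the free dione is drawn as the (3'R) diketo form of the target but will exist as an enol/epimer mixture. The (3'R) diketo form is assumed to be the one reached under thermodynamic control.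
- When the lactic acid stereocentre is relayed through the acetal carbon, the new C7–C8 bond takes the place of the alpha-hydrogen. (7S) therefore requires (R)-lactic acid; an (S)-lactate would lead to the (7R) series. This corrects the choice of lactate enantiomer.
- Isochromene numbering of the target (C1 to C8a, lactone atoms primed) is used for all intermediates.

## Route

Step 1
Reactants: 1 (S)-2-methylbutan-1-ol
Product: 3 (2E,4S)-2,4-dimethylhex-2-enal, via (S)-2-methylbutanal 2 (not isolated)
Conditions: TEMPO (10 mol %), PhI(OAc)2, CH2Cl2, rt; then Ph3P=C(Me)CHO, toluene, 80 °C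
Reagents that add atoms: 2-(triphenylphosphoranylidene)propanal, CC(C=O)=P(c1ccccc1)(c1ccccc1)c1ccccc1
Why: Oxoammonium oxidation stops at the aldehyde, which is consumed in the same flask and so is not stored in its epimerisable form; Wittig olefination with the formyl-stabilised ylide should give the E trisubstituted enal, and the stereocentre is carried over from 1.

Step 2
Reactants: 3 (2E,4S)-2,4-dimethylhex-2-enal
Product: 4 ethyl (2E,4E,6S)-4,6-dimethylocta-2,4-dienoate
Conditions: (EtO)2P(O)CH2CO2Et, NaH, THF, 0 °C to rt
Reagents that add atoms: triethyl phosphonoacetate, CCOC(=O)CP(=O)(OCC)OCC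
Why: Horner–Wadsworth–Emmons olefination with a stabilised phosphonate should be E-selective; no amine is present, so the gamma-stereocentre cannot be lost through a dienamine.

Step 3
Reactants: 4 ethyl (2E,4E,6S)-4,6-dimethylocta-2,4-dienoate
Product: 5 (2E,4E,6S)-4,6-dimethylocta-2,4-dienoic acid
Conditions: LiOH, THF/MeOH/H2O, rt; then 1 M HCl
Reagents that add atoms: lithium hydroxide, [Li+].[OH-]
Why: Ester saponification; the dienoate has no sp3 alpha-hydrogen and the remote stereocentre is not acidified.

Step 4
Reactants: 6 (E)-4-(dimethylamino)but-3-en-2-one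
Product: 8 2-[(dimethylamino)methylidene]-3-oxobutanal, via vinamidinium chloride 7 (not isolated)
Conditions: [Me2N=CHCl]Cl, CH2Cl2, 0 °C to rt; then aq. K2CO3, 0 °C
Reagents that add atoms: (chloromethylene)dimethyliminium chloride, C[N+](C)=CCl.[Cl-]; water, O
Why: Vilsmeier–Haack C-formylation at the nucleophilic alpha-carbon of the enaminone gives a symmetrical 2-acetyl vinamidinium salt; mild basic hydrolysis frees one of the two equivalent arms as the aldehyde.

Step 5
Reactants: 5 (2E,4E,6S)-4,6-dimethylocta-2,4-dienoic acid; 8 2-[(dimethylamino)methylidene]-3-oxobutanal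
Product: 11 6-[(1E,3E,5S)-3,5-dimethylhepta-1,3-dien-1-yl]-4-oxo-4H-pyran-3-carbaldehyde, via dienoyl chloride 9 (not isolated), via diketo enaminone 10 (not isolated)
Conditions: (COCl)2, DMF (cat.), CH2Cl2, 0 °C to rt, evaporate; 8, then LiN(SiMe3)2 (2.2 equiv), THF, −78 °C; AcOH, −78 °C to rt
Reagents that add atoms: none
Why: In situ Claisen-type C-acylation of the enaminone enolate at the acetyl methyl group, then acid-promoted addition–elimination of the new enol oxygen at an aminomethylene carbon with loss of dimethylamine, is the established 4-pyranone annulation of 2-aminomethylene 1,3-dicarbonyl compounds; the formyl group is a vinylogous formamide during the enolate stage, and because the two one-carbon arms are equivalent either closure gives 11.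

Step 6
Reactants: 12 methyl (S)-3-hydroxybutanoate
Product: 13 tert-butyl (5S)-5-hydroxy-3-oxohexanoate
Conditions: t-BuOAc, LiN(i-Pr)2 (3.2 equiv), THF, −78 to −20 °C; AcOH
Reagents that add atoms: tert-butyl acetate, CC(=O)OC(C)(C)C
Why: Claisen condensation of excess lithium enolate with the hydroxy ester (alkoxide formed first, product held as its enolate); the carbinol stereocentre is not involved.

Step 7
Reactants: 13 tert-butyl (5S)-5-hydroxy-3-oxohexanoate
Product: 14 (6S)-6-methyloxane-2,4-dione
Conditions: TFA, CH2Cl2, rt
Reagents that add atoms: none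
Why: Acidolysis of the tert-butyl ester and lactonisation of the delta-hydroxy beta-keto acid, which closes faster than it decarboxylates; C6' keeps its configuration because the C–O bond is not broken.

Step 8
Reactants: 11 6-[(1E,3E,5S)-3,5-dimethylhepta-1,3-dien-1-yl]-4-oxo-4H-pyran-3-carbaldehyde; 14 (6S)-6-methyloxane-2,4-dione
Product: 15 (6S)-3-({6-[(1E,3E,5S)-3,5-dimethylhepta-1,3-dien-1-yl]-4-oxo-4H-pyran-3-yl}methylidene)-6-methyloxane-2,4-dione (E/Z mixture)
Conditions: piperidinium acetate (10 mol %), 4 Å molecular sieves, CH2Cl2, 0 °C to rt; 11 in slight excess, 14 added slowly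
Reagents that add atoms: none
Why: Knoevenagel condensation of an electron-poor aldehyde with a strongly acidic cyclic dione; donation from O2 through C1=C8a stabilises the alkylidene dione and slow addition of 14 should suppress the 2:1 adduct; the alkene geometry is irrelevant because C8 becomes sp3 in step 10.

Step 9
Reactants: 16 (R)-lactic acid
Product: 17 (2R,5R)-2-tert-butyl-5-methyl-1,3-dioxolan-4-one
Conditions: t-BuCHO, TsOH (cat.), pentane, reflux with water separator; crystallisation, −78 °C
Reagents that add atoms: pivalaldehyde, CC(C)(C)C=O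
Why: Acetalisation of the alpha-hydroxy acid (self-regeneration of stereocentres); the cis acetal is favoured and purified by crystallisation, and its acetal carbon stores the configuration of 16 after C5 is made trigonal.

Step 10
Reactants: 17 (2R,5R)-2-tert-butyl-5-methyl-1,3-dioxolan-4-one; 15 (6S)-3-({6-[(1E,3E,5S)-3,5-dimethylhepta-1,3-dien-1-yl]-4-oxo-4H-pyran-3-yl}methylidene)-6-methyloxane-2,4-dione
Product: 19 (2R,5S)-2-tert-butyl-5-[(S)-{6-[(1E,3E,5S)-3,5-dimethylhepta-1,3-dien-1-yl]-4-oxo-4H-pyran-3-yl}[(3R,6S)-6-methyl-2,4-dioxooxan-3-yl]methyl]-5-methyl-1,3-dioxolan-4-one, via lithium dioxolanone enolate 18 (not isolated)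
Conditions: LiN(i-Pr)2, THF, −78 °C; 15 in THF, −78 °C; AcOH, −78 °C
Reagents that add atoms: none
Why: Michael addition of a dioxolanone lithium enolate to an alkylidene 1,3-dicarbonyl compound, a known combination; C7 is set by attack anti to the tert-butyl group (the new bond replaces the former alpha-hydrogen, giving 7S), and C8 is expected to be set by a lithium-bridged closed transition state with the dione carbonyl over the O–Li/methyl flank, the pyranonyl group pointing away from the dioxolanone ring and the C8 hydrogen over it, which corresponds to the 8S adduct.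

Step 11
Reactants: 19 (2R,5S)-2-tert-butyl-5-[(S)-{6-[(1E,3E,5S)-3,5-dimethylhepta-1,3-dien-1-yl]-4-oxo-4H-pyran-3-yl}[(3R,6S)-6-methyl-2,4-dioxooxan-3-yl]methyl]-5-methyl-1,3-dioxolan-4-one
Product: 20 (2S,3S)-3-{6-[(1E,3E,5S)-3,5-dimethylhepta-1,3-dien-1-yl]-4-oxo-4H-pyran-3-yl}-2-hydroxy-2-methyl-3-[(3R,6S)-6-methyl-2,4-dioxooxan-3-yl]propanoic acid
Conditions: LiOH, THF/H2O, 0 °C to rt; then 1 M HCl to pH 3
Reagents that add atoms: lithium hydroxide, [Li+].[OH-]
Why: Hydroxide opens the activated acylal ester and the hemiacetal collapses to pivalaldehyde; the dione is present as its enolate so neither lactone carbonyl is attacked, and C7 (quaternary) and C8 (not acidic) are untouched.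

Step 12
Reactants: 20 (2S,3S)-3-{6-[(1E,3E,5S)-3,5-dimethylhepta-1,3-dien-1-yl]-4-oxo-4H-pyran-3-yl}-2-hydroxy-2-methyl-3-[(3R,6S)-6-methyl-2,4-dioxooxan-3-yl]propanoic acid
Product: 22 5-[(1S,2S)-2-carboxy-2-hydroxy-1-[(3R,6S)-6-methyl-2,4-dioxooxan-3-yl]propyl]-2-[(1E,3E,5S)-3,5-dimethylhepta-1,3-dien-1-yl]-4-methylpyrylium tetrafluoroborate, via tertiary pyranol 21 (not isolated)
Conditions: MeMgBr (5 equiv), THF, −40 to 0 °C; then HBF4·OEt2, Et2O, −20 °C; salt precipitated and used at once
Reagents that add atoms: methylmagnesium bromide, C[Mg]Br; tetrafluoroboric acid, [H+].F[B-](F)(F)F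
Why: The first three equivalents turn the carboxyl, the tertiary hydroxyl and the dione into magnesium carboxylate, alkoxide and enolate, which are inert to the Grignard reagent; the fourth adds 1,2 to the 4-pyranone carbonyl, and acid ionises the doubly vinylic tertiary carbinol to the aromatic pyrylium cation, the classical route from 4-pyranones to 4-alkylpyrylium salts.

Step 13
Reactants: 22 5-[(1S,2S)-2-carboxy-2-hydroxy-1-[(3R,6S)-6-methyl-2,4-dioxooxan-3-yl]propyl]-2-[(1E,3E,5S)-3,5-dimethylhepta-1,3-dien-1-yl]-4-methylpyrylium tetrafluoroborate
Product: 25 (7S,8S)-3-[(1E,3E,5S)-3,5-dimethylhepta-1,3-dien-1-yl]-7-hydroxy-7-methyl-8-[(3R,6S)-6-methyl-2,4-dioxooxan-3-yl]-7,8-dihydro-6H-isochromen-6-one, via methylenepyran hydroxy acid 23 (not isolated), via O-carboxyanhydride 24 (not isolated)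
Conditions: i-Pr2NEt (3 equiv), MeCN (0.005 M), −30 °C; CDI (2.5 equiv), −30 °C to rt; pH 4 phosphate buffer
Reagents that add atoms: none
Why: Proposed new method: the amine first converts 22 into its neutral anhydrobase 23 (carboxylate and dione enolate as ammonium salts) before any imidazole is present, and CDI then turns the alpha-hydroxy carboxylate, through the acyl imidazolyl carbonate and 5-exo attack of the tertiary hydroxyl, into the five-membered O-carboxyanhydride 24, which ties up both oxygen nucleophiles on C7. The exocyclic carbon C5 of the 4-methylenepyran, the terminus of two enol ether systems, adds to the anhydride carbonyl C6; collapse of the tetrahedral intermediate opens the small ring, loss of CO2 frees the C7 hydroxyl, and deprotonation at C5 of the resulting acylmethylpyrylium gives the vinylogous ester 25. The closest known reaction type is C-acylation of 4-methylenepyrans (anhydrobases of 4-methylpyrylium salts) at the exocyclic carbon by acid chlorides and anhydrides; ring-opening of an O-carboxyanhydride by such a carbon nucleophile has not been shown, hence the label. The carbocycle (C5, C6, C7, C8, C8a, C4a) closes in 6-exo-trig mode at the C6 carbonyl, with nucleophile and electrophile on the adjacent ring carbons C4a and C8a, so no strained alternative competes. No stereocentre is formed: C7 is quaternary and C8 is not acidified by the neutral anhydrobase, so both are carried over. The step needs C6 to be chosen over the lactone carbonyls C2' and C4' and over intermolecular acylation; the dione is an enolate and therefore not electrophilic, C6 is the only activated carboxyl, and the reaction is run dilute. O-acylation of the dione enolate by C6 or by CDI would give an enol ester that is itself an acyl donor and should either pass the acyl group on to C5 or revert on work-up.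

Step 14
Reactants: 25 (7S,8S)-3-[(1E,3E,5S)-3,5-dimethylhepta-1,3-dien-1-yl]-7-hydroxy-7-methyl-8-[(3R,6S)-6-methyl-2,4-dioxooxan-3-yl]-7,8-dihydro-6H-isochromen-6-one
Product: 26 (7S,8S)-5-chloro-8-[(6S)-3-chloro-6-methyl-2,4-dioxooxan-3-yl]-3-[(1E,3E,5S)-3,5-dimethylhepta-1,3-dien-1-yl]-7-hydroxy-7-methyl-7,8-dihydro-6H-isochromen-6-one (C3' epimers)
Conditions: NCS (2.2 equiv), MeCN, 0 °C to rt
Reagents that add atoms: N-chlorosuccinimide, O=C1CCC(=O)N1Cl
Why: Electrophilic chlorination at C5, the alpha-carbon of the vinylogous ester and the usual site of halogenation of this chromophore; the dione enol is expected to be chlorinated as well, so two equivalents are used to converge on one constitution whichever site reacts first.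

Step 15
Reactants: 26 (7S,8S)-5-chloro-8-[(6S)-3-chloro-6-methyl-2,4-dioxooxan-3-yl]-3-[(1E,3E,5S)-3,5-dimethylhepta-1,3-dien-1-yl]-7-hydroxy-7-methyl-7,8-dihydro-6H-isochromen-6-one
Product: 27 (7S,8S)-5-chloro-3-[(1E,3E,5S)-3,5-dimethylhepta-1,3-dien-1-yl]-7-hydroxy-7-methyl-8-[(3R,6S)-6-methyl-2,4-dioxooxan-3-yl]-7,8-dihydro-6H-isochromen-6-one
Conditions: Zn dust, AcOH, THF, 0 °C, short contact time
Reagents that add atoms: none
Why: Reductive dehalogenation of an alpha-chloro beta-dicarbonyl compound through its zinc enolate is very easy, whereas the vinylic C5–Cl bond should not react; protonation of the enolate returns the dione, whose C3' centre settles by equilibration through the enol.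

## Compound list

1 | (S)-2-methylbutan-1-ol | CC[C@H](C)CO | starting material
2 | (S)-2-methylbutanal | CC[C@H](C)C=O | intermediate
3 | (2E,4S)-2,4-dimethylhex-2-enal | CC[C@H](C)/C=C(C)/C=O | intermediate
4 | ethyl (2E,4E,6S)-4,6-dimethylocta-2,4-dienoate | CC[C@H](C)/C=C(C)/C=C/C(=O)OCC | intermediate
5 | (2E,4E,6S)-4,6-dimethylocta-2,4-dienoic acid | CC[C@H](C)/C=C(C)/C=C/C(=O)O | intermediate
6 | (E)-4-(dimethylamino)but-3-en-2-one | CC(=O)/C=C/N(C)C | starting material
7 | N-[2-acetyl-3-(dimethylamino)prop-2-en-1-ylidene]-N-methylmethanaminium chloride | CC(=O)C(C=[N+](C)C)=CN(C)C.[Cl-] | intermediate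
8 | 2-[(dimethylamino)methylidene]-3-oxobutanal | CC(=O)C(C=O)=CN(C)C | intermediate
9 | (2E,4E,6S)-4,6-dimethylocta-2,4-dienoyl chloride | CC[C@H](C)/C=C(C)/C=C/C(Cl)=O | intermediate
10 | (6E,8E,10S)-2-[(dimethylamino)methylidene]-8,10-dimethyl-3,5-dioxododeca-6,8-dienal | CC[C@H](C)/C=C(C)/C=C/C(=O)CC(=O)C(C=O)=CN(C)C | intermediate
11 | 6-[(1E,3E,5S)-3,5-dimethylhepta-1,3-dien-1-yl]-4-oxo-4H-pyran-3-carbaldehyde | CC[C@H](C)/C=C(C)/C=C/C1=CC(=O)C(C=O)=CO1 | intermediate
12 | methyl (S)-3-hydroxybutanoate | C[C@H](O)CC(=O)OC | starting material
13 | tert-butyl (5S)-5-hydroxy-3-oxohexanoate | C[C@H](O)CC(=O)CC(=O)OC(C)(C)C | intermediate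
14 | (6S)-6-methyloxane-2,4-dione | C[C@H]1CC(=O)CC(=O)O1 | intermediate
15 | (6S)-3-({6-[(1E,3E,5S)-3,5-dimethylhepta-1,3-dien-1-yl]-4-oxo-4H-pyran-3-yl}methylidene)-6-methyloxane-2,4-dione (E/Z mixture at the exocyclic double bond) | CC[C@H](C)/C=C(C)/C=C/C1=CC(=O)C(C=C2C(=O)C[C@H](C)OC2=O)=CO1 | intermediate
16 | (R)-lactic acid | C[C@@H](O)C(=O)O | starting material
17 | (2R,5R)-2-tert-butyl-5-methyl-1,3-dioxolan-4-one (cis) | C[C@H]1O[C@@H](C(C)(C)C)OC1=O | intermediate
18 | lithium (2R)-2-tert-butyl-5-methyl-1,3-dioxol-4-olate | CC1=C([O-])O[C@H](C(C)(C)C)O1.[Li+] | intermediate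
19 | (2R,5S)-2-tert-butyl-5-[(S)-{6-[(1E,3E,5S)-3,5-dimethylhepta-1,3-dien-1-yl]-4-oxo-4H-pyran-3-yl}[(3R,6S)-6-methyl-2,4-dioxooxan-3-yl]methyl]-5-methyl-1,3-dioxolan-4-one | CC[C@H](C)/C=C(C)/C=C/C1=CC(=O)C(=CO1)[C@H]([C@@H]3C(=O)C[C@H](C)OC3=O)[C@]2(C)O[C@@H](C(C)(C)C)OC2=O | intermediate
20 | (2S,3S)-3-{6-[(1E,3E,5S)-3,5-dimethylhepta-1,3-dien-1-yl]-4-oxo-4H-pyran-3-yl}-2-hydroxy-2-methyl-3-[(3R,6S)-6-methyl-2,4-dioxooxan-3-yl]propanoic acid | CC[C@H](C)/C=C(C)/C=C/C1=CC(=O)C(=CO1)[C@H]([C@@H]3C(=O)C[C@H](C)OC3=O)[C@](C)(O)C(=O)O | intermediate
21 | (2S,3S)-3-{6-[(1E,3E,5S)-3,5-dimethylhepta-1,3-dien-1-yl]-4-hydroxy-4-methyl-4H-pyran-3-yl}-2-hydroxy-2-methyl-3-[(3R,6S)-6-methyl-2,4-dioxooxan-3-yl]propanoic acid (pyran C4 epimers) | CC[C@H](C)/C=C(C)/C=C/C1=CC(C)(O)C(=CO1)[C@H]([C@@H]3C(=O)C[C@H](C)OC3=O)[C@](C)(O)C(=O)O | intermediate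
22 | 5-[(1S,2S)-2-carboxy-2-hydroxy-1-[(3R,6S)-6-methyl-2,4-dioxooxan-3-yl]propyl]-2-[(1E,3E,5S)-3,5-dimethylhepta-1,3-dien-1-yl]-4-methylpyrylium tetrafluoroborate | CC[C@H](C)/C=C(C)/C=C/C1=CC(C)=C(C=[O+]1)[C@H]([C@@H]3C(=O)C[C@H](C)OC3=O)[C@](C)(O)C(=O)O.F[B-](F)(F)F | intermediate
23 | (2S,3S)-3-{6-[(1E,3E,5S)-3,5-dimethylhepta-1,3-dien-1-yl]-4-methylidene-4H-pyran-3-yl}-2-hydroxy-2-methyl-3-[(3R,6S)-6-methyl-2,4-dioxooxan-3-yl]propanoic acid | CC[C@H](C)/C=C(C)/C=C/C1=CC(=C)C(=CO1)[C@H]([C@@H]3C(=O)C[C@H](C)OC3=O)[C@](C)(O)C(=O)O | intermediate
24 | (5S)-5-[(S)-{6-[(1E,3E,5S)-3,5-dimethylhepta-1,3-dien-1-yl]-4-methylidene-4H-pyran-3-yl}[(3R,6S)-6-methyl-2,4-dioxooxan-3-yl]methyl]-5-methyl-1,3-dioxolane-2,4-dione | CC[C@H](C)/C=C(C)/C=C/C1=CC(=C)C(=CO1)[C@H]([C@@H]3C(=O)C[C@H](C)OC3=O)[C@]2(C)OC(=O)OC2=O | intermediate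
25 | (7S,8S)-3-[(1E,3E,5S)-3,5-dimethylhepta-1,3-dien-1-yl]-7-hydroxy-7-methyl-8-[(3R,6S)-6-methyl-2,4-dioxooxan-3-yl]-7,8-dihydro-6H-isochromen-6-one | CC[C@H](C)/C=C(C)/C=C/C1=CC2=CC(=O)[C@@](C)(O)[C@@H]([C@@H]3C(=O)C[C@H](C)OC3=O)C2=CO1 | intermediate
26 | (7S,8S)-5-chloro-8-[(6S)-3-chloro-6-methyl-2,4-dioxooxan-3-yl]-3-[(1E,3E,5S)-3,5-dimethylhepta-1,3-dien-1-yl]-7-hydroxy-7-methyl-7,8-dihydro-6H-isochromen-6-one (C3' epimers) | CC[C@H](C)/C=C(C)/C=C/C1=CC2=C(Cl)C(=O)[C@@](C)(O)[C@@H](C3(Cl)C(=O)C[C@H](C)OC3=O)C2=CO1 | intermediate
27 | (7S,8S)-5-chloro-3-[(1E,3E,5S)-3,5-dimethylhepta-1,3-dien-1-yl]-7-hydroxy-7-methyl-8-[(3R,6S)-6-methyl-2,4-dioxooxan-3-yl]-7,8-dihydro-6H-isochromen-6-one | CC[C@H](C)/C=C(C)/C=C/C1=CC2=C(Cl)C(=O)[C@@](C)(O)[C@@H]([C@@H]3C(=O)C[C@H](C)OC3=O)C2=CO1 | target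

## Step count and least certain steps

Total: 15 steps. Longest linear sequence: 11 steps from 1 (steps 1, 2, 3, 5, 8, 10, 11, 12, 13, 14, 15). Steps 4, 6, 7 and 9 are on side branches.

**Step 13 (key step, carries the label).**
- Most likely failure: acylation of the dione enolate oxygen by the activated C6 carboxyl (a six-membered enol lactone) or intermolecular acylation outrunning attack by C5, because the anhydride carbonyl is flanked by a quaternary carbon. A second failure mode is addition of imidazole or the carboxylate to C1, followed by opening of the pyran ring.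
- Fallback (known chemistry), from 22 back to 25: three equivalents of Et3N in CH2Cl2 at −30 °C would give 23. 2,4,6-Trichlorobenzoyl chloride, whose di-ortho-substituted carbonyl should react with the carboxylate oxygen but not with the carbon nucleophile, would then give the mixed 2,4,6-trichlorobenzoic anhydride F1. Warming under dilution should close the ring by C-acylation of the anhydrobase by a carboxylic anhydride, the acyl-donor class for which this reaction is established. Attack would go to the aliphatic carbonyl because the aroyl carbonyl is shielded. The tertiary hydroxyl stays free and is too hindered to interfere.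

**Step 10.**
- Most likely failure: poor facial selectivity at C8, since the closed transition state is only one of several arrangements of similar energy. Conjugate attack at C1 of the pyranone, or proton transfer from C5' of 15 to the basic enolate, are also possible.
- Fallback, from 17 back to 19: LiN(i-Pr)2 and Me3SiCl would give the silyl ketene acetal (2R)-2-tert-butyl-5-methyl-4-[(trimethylsilyl)oxy]-1,3-dioxole F2. A Mukaiyama–Michael addition of F2 to 15, catalysed by Cu(OTf)2 with a C2-symmetric tert-butyl bis(oxazoline) ligand, would follow. The copper centre chelates the two dione carbonyls, and the ligand enantiomer would be chosen so that it shields the C8 face leading to the unwanted epimer. The acetal still directs C7, and no strong base is present. The silyl enol ether adduct F3 would be hydrolysed to 19 on acidic work-up.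

**Step 12.**
- Most likely failure: precipitation of the magnesium trisalt before the addition takes place, or conjugate addition of the Grignard reagent at the unsubstituted C1 followed by ring-opening.
- Fallback, from 20 back to 22: tert-butyl 2,2,2-trichloroacetimidate would give the tert-butyl ester F4, whose neopentyl-type ester carbonyl should resist MeMgBr. Only an alkoxide and an enolate then have to be carried through the addition, which should give the pyranol F5. HBF4·OEt2 would ionise the carbinol and cleave the tert-butyl ester in the same operation, returning 22.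

**Step 5.**
- Most likely failure: self-condensation of the enolate of 8 at the formyl group of a second molecule, or acylation on oxygen, because the formyl group is only electronically masked.
- Fallback, from 5 (through 9) back to 11: the same in situ acylation would be run on commercial ethyl 2-[(dimethylamino)methylidene]-3-oxobutanoate. This is the substrate class on which the annulation is established. It should give the open-chain diketo enaminone ester F6 and, after acid, the pyranone ester F7. Me3SnOH would hydrolyse F7 to the acid F8 under neutral conditions. (COCl)2 would give the acid chloride F9, and LiAlH(Ot-Bu)3 at −78 °C would reduce it to 11 without touching the ring.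

**Steps 14 and 15, taken together.**
- Most likely failure: chlorination spreading to C4 or the side-chain diene under the excess of reagent, or over-reduction of the chromophore by zinc.
- Fallback, from 25 directly to 27: Ac2O and pyridine at 0 °C would give the enol acetate F10. The hindered tertiary alcohol should not react, and the masked dione, as a vinylogous anhydride, is electron-poor. One equivalent of NCS should then chlorinate only C5, giving F11. NaHCO3 in methanol at 0 °C would remove the enol acetate and return 27. No reductant is needed.

## Further compounds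

F1 | step 13 | mixed 2,4,6-trichlorobenzoic anhydride of 23 | CC[C@H](C)/C=C(C)/C=C/C1=CC(=C)C(=CO1)[C@H]([C@@H]3C(=O)C[C@H](C)OC3=O)[C@](C)(O)C(=O)OC(=O)c2c(Cl)cc(Cl)cc2Cl
F2 | step 10 | (2R)-2-tert-butyl-5-methyl-4-[(trimethylsilyl)oxy]-1,3-dioxole | CC1=C(O[Si](C)(C)C)O[C@H](C(C)(C)C)O1
F3 | step 10 | 4'-O-trimethylsilyl enol ether of 19 | CC[C@H](C)/C=C(C)/C=C/C1=CC(=O)C(=CO1)[C@H](C3=C(O[Si](C)(C)C)C[C@H](C)OC3=O)[C@]2(C)O[C@@H](C(C)(C)C)OC2=O
F4 | step 12 | tert-butyl ester of 20 | CC[C@H](C)/C=C(C)/C=C/C1=CC(=O)C(=CO1)[C@H]([C@@H]3C(=O)C[C@H](C)OC3=O)[C@](C)(O)C(=O)OC(C)(C)C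
F5 | step 12 | tert-butyl ester of 21 (pyran C4 epimers) | CC[C@H](C)/C=C(C)/C=C/C1=CC(C)(O)C(=CO1)[C@H]([C@@H]3C(=O)C[C@H](C)OC3=O)[C@](C)(O)C(=O)OC(C)(C)C
F6 | step 5 | ethyl (6E,8E,10S)-2-[(dimethylamino)methylidene]-8,10-dimethyl-3,5-dioxododeca-6,8-dienoate | CC[C@H](C)/C=C(C)/C=C/C(=O)CC(=O)C(C(=O)OCC)=CN(C)C
F7 | step 5 | ethyl 6-[(1E,3E,5S)-3,5-dimethylhepta-1,3-dien-1-yl]-4-oxo-4H-pyran-3-carboxylate | CC[C@H](C)/C=C(C)/C=C/C1=CC(=O)C(C(=O)OCC)=CO1
F8 | step 5 | 6-[(1E,3E,5S)-3,5-dimethylhepta-1,3-dien-1-yl]-4-oxo-4H-pyran-3-carboxylic acid | CC[C@H](C)/C=C(C)/C=C/C1=CC(=O)C(C(=O)O)=CO1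
F9 | step 5 | 6-[(1E,3E,5S)-3,5-dimethylhepta-1,3-dien-1-yl]-4-oxo-4H-pyran-3-carbonyl chloride | CC[C@H](C)/C=C(C)/C=C/C1=CC(=O)C(C(Cl)=O)=CO1
F10 | step 14 | 4'-O-acetyl enol ester of 25 | CC[C@H](C)/C=C(C)/C=C/C1=CC2=CC(=O)[C@@](C)(O)[C@@H](C3=C(OC(C)=O)C[C@H](C)OC3=O)C2=CO1
F11 | step 14 | 4'-O-acetyl enol ester of 27 | CC[C@H](C)/C=C(C)/C=C/C1=CC2=C(Cl)C(=O)[C@@](C)(O)[C@@H](C3=C(OC(C)=O)C[C@H](C)OC3=O)C2=CO1
A1 | alternative 1 | 7-O-triethylsilyl 4'-O-methyl derivative of 25 | CC[C@H](C)/C=C(C)/C=C/C1=CC2=CC(=O)[C@@](C)(O[Si](CC)(CC)CC)[C@@H](C3=C(OC)C[C@H](C)OC3=O)C2=CO1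
A2 | alternative 1 | open-chain diynone aldehyde (C1 aldehyde, C5≡C4a and C4≡C3 alkynes, C7 triethylsilyl ether, lactone methyl enol ether) | CC[C@H](C)/C=C(C)/C=C/C#CC#CC(=O)[C@@](C)(O[Si](CC)(CC)CC)[C@H](CC=O)C3=C(OC)C[C@H](C)OC3=O
A3 | alternative 2 | 2-chloro-4-(hydroxymethylidene)-3-methylcyclohex-2-enone with the C7 carbinol and the C8 lactone | O/C=C1/C(C)=C(Cl)C(=O)[C@@](C)(O)[C@H]1[C@@H]2C(=O)C[C@H](C)OC2=O
A4 | alternative 2 | (2S,4E)-4-chloro-2-hydroxy-2,5-dimethyl-3-oxohept-4-enedial | O=C[C@](C)(O)C(=O)/C(Cl)=C(C)\CC=O
A5 | alternative 3 | 7-O-triethylsilyl 4'-O-methyl derivative of 27 | CC[C@H](C)/C=C(C)/C=C/C1=CC2=C(Cl)C(=O)[C@@](C)(O[Si](CC)(CC)CC)[C@@H](C3=C(OC)C[C@H](C)OC3=O)C2=CO1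
A6 | alternative 3 | 2-chloro-4-[(dimethylamino)methylidene]-3-methylcyclohex-2-enone with the C7 triethylsilyl ether and the C8 lactone methyl enol ether | CN(C)/C=C1/C(C)=C(Cl)C(=O)[C@@](C)(O[Si](CC)(CC)CC)[C@H]1C2=C(OC)C[C@H](C)OC2=O
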